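## Structural features

Squamatic acid (27) is a depside. It has two benzene rings, each with five substituents and one hydrogen, joined only by an ester between the C1 carboxyl carbon of ring A and the C4' oxygen of ring B. Ring A carries in sequence the ester carbonyl (C1), OH (C2), CO2H (C3), OMe (C4), H (C5) and CH3 (C6). Ring B carries CO2H (C1'), OH (C2'), CH3 (C3'), the ester oxygen (C4'), H (C5') and CH3 (C6'). There is no stereocentre, so the task is one of regiochemistry and functional-group compatibility only. The fragile parts are the aryl ester link (cleaved by alkoxides, hydroxide, amines and hard organometallics), the two salicylic acid units (prone to decarboxylation) and the electron-rich positions C5 and C5' (prone to halogenation). The real difficulty is the contiguous C1–C4 array of ring A: a carbon must be placed at C3 between two oxygens, although C5, para to the C2 hydroxyl, is expected to be the more reactive site toward electrophiles. In addition, the two ring B phenols must be differentiated. The key step exploits the fact that the C2 hydroxyl and the C3 carboxyl carbon are neighbours and that the C4 methoxy group sits beside C3: a C2–C3 aryne of ring A can take up oxygen at C2 and carbon at C3 in one operation, with the methoxy group polarising the triple bond.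

## Logic of the disconnections

**27 ⇒ 26.** The two O–CH2Ph bonds (ester at C1', ether at C2') are cut last. Hydrogenolysis is neutral and spares the depside ester, and the benzyl groups keep the ring B acid and phenol silent through all basic, organometallic and aryne chemistry. The forward step requires that nothing else in 26 be reducible.

**26 ⇒ 25.** The C3 carboxyl is traced back to the aldehyde, because the aryne step delivers the formyl oxidation level. The forward step must oxidise a hindered salicylaldehyde without chlorinating C5 or C5'.

**25 ⇒ 20 + 21.** The C2–O and C3–C(formyl) bonds are cut together. They sit on adjacent ring carbons, so both can be formed across a C2–C3 triple bond, with 21 supplying the phenol oxygen and the formyl carbon. The precursor 20 then needs only silicon at C3 and a sulfonate at C2. The forward step must generate the aryne under conditions that two esters tolerate and must place oxygen at C2, not C3.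

**20 ⇒ 16.** The C3–Si and O–S bonds are cut, leading to an ortho-bromophenol. The forward step is O-silylation, bromine–lithium exchange, 1,3 oxygen-to-carbon silyl shift and O-sulfonylation. The exchange must outrun addition to the esters, which is why both esters of 16 are flanked by two ortho substituents.

**16 ⇒ 8 + 14.** The ester C(=O)–O bond is cut, giving two fragments of similar size. The forward step must acylate a hindered phenol with a hindered salicylic acid without protecting the C2 hydroxyl of 8, and 14 must expose only its C4' hydroxyl.

**8 ⇒ 7 ⇒ 5 ⇒ 3 ⇒ 1.** The cuts are, in turn, the acid back to the aldehyde, the C2 O–H back to O–CH3, the C1–CHO bond and the C3–Br bond. In 3 the bromine lies on the symmetry axis of 1 between two equivalent methoxy groups, and the two remaining ring positions are equivalent. The C3 placeholder is therefore fixed by symmetry and not by an electrophilic substitution of a 2-hydroxy-4-methoxy-6-methylbenzoate, which would favour C5. The forward route needs one chelation-controlled demethylation (7 from 5), which the carbonyl group next to C2 provides.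

**14 ⇒ 13 ⇒ 11 ⇒ 10 ⇒ 9.** The cuts are the O–allyl bond, the two ether O–C bonds, the ester O–CH2Ph bond and the C1'–CO2H bond. The symmetry of 9 makes the carboxylation unambiguous. The forward route relies on the usual order of phenol reactivity in 11 (free C4' hydroxyl before the hydrogen-bonded C2' hydroxyl) and uses a temporary allyl group to invert it.

## Other disconnections considered

**Alternative 1:** The cut removes the C1–C2, C2–C3 and C4–C5 bonds of ring A, so ring A is assembled on a preformed ring B ester. The forward key step would be irradiation of the diazo enone A2 (the ring B ester of (E)-5-diazo-3-methyl-4-oxopent-2-enoic acid) with the ynol ether A3. Wolff rearrangement gives a vinylketene, and its carbonyl carbon joins the oxygen-free alkyne carbon in a [2+2] cycloaddition. A 4-electron ring opening, a 6-electron electrocyclisation and tautomerisation would then give A1.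
- In its favour: every substituent of ring A, including the C3 carbon, is placed by the connectivity of the two components. On regiochemical certainty this is at least the equal of the chosen plan, and better than the aryne step taken alone, whose orientation depends on a balance between two flanking groups.
- Against it: A2 combines a diazo ketone, an enoate and an aryl ester, and its preparation from 14 involves base-mediated diazo transfer next to a cleavable ester. The photolysis must proceed in a molecule with three benzenoid chromophores and an aryl ester that can itself undergo photochemical acyl shift. A3 is a sensitive ynol ether that needs its own sequence.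
- Comparison: A1 holds C3 at the alcohol level, so four steps would follow the key step (desilylation, two oxidations, hydrogenolysis) against two in the chosen plan. The mechanism is a pericyclic cascade, whereas the chosen route uses polar aryne chemistry. The ring B work is identical. The overall count is estimated to be similar or somewhat longer, with more sensitive intermediates.

**Alternative 2:** The cut removes the depside C–O bond and the C1–C6 bond of ring A. The forward key step would heat the diketo-dioxinone A5 with 11. A transient acylketene should acylate the free C4' hydroxyl, and the resulting open-chain tricarbonyl ester should close by aldol condensation and aromatise to A4.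
- In its favour: one operation forms both the depside bond and ring A, without organometallic reagents. It uses 11 directly, so the allyl/benzyl differentiation of ring B is not needed; in protecting-group economy this alternative is the better plan. The overall sequence could be shorter (about nine to ten steps).
- Against it: A4 lacks the C4 O-methyl group and the C3 carbon. Both must be introduced on a compound with three free phenols and three nucleophilic ring positions (C3, C5, C5'). C3, flanked by two hydroxyls, is a reasonable site for a phenol-directed formylation, but C5', para to the free C2' hydroxyl, competes. The base needed for aromatisation also threatens the aryl ester.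
- Comparison: the alternative is better on step count and worse on the reliability of the late C3 functionalisation. The chosen route settles that point by symmetry in step 1 and by the aryne in step 11.

**Alternative 3:** The cut removes the C5–C6 and C1–C2 bonds of ring A. The forward key step would be a [4+2] cycloaddition of the Brassard diene A8 with the ring B but-2-ynoate A7 (made from 14), followed by elimination and desilylation to give A6.
- In its favour: the 2-hydroxy-4-methoxy-6-methyl pattern arises directly, with orientation fixed by the polarity of the diene. The ring B protection is the same as in the chosen plan. A6 would need only a phenol-directed ortho-formylation to reach 25, so the route would be about nine steps; on step count this is better than the chosen plan.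
- Against it: a β-methyl ynoate is a sluggish dienophile, and at the temperatures needed the diene tends to decompose or transfer its silyl group. The aryl ester must survive these conditions. The C3 carbon still comes from a separate substitution whose selectivity for C3 over C5 rests on chelation to the C2 oxygen.
- Comparison: the alternative is structurally the simplest and mechanistically the most direct. It is less secure at two points, the cycloaddition reactivity and the C3 against C5 selectivity, where the chosen plan is controlled by symmetry and by the polarisation of the aryne.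

Key step: step 11

Remarks on the chemistry:
- 27 is achiral, so no step sets or must preserve configuration.
- The silyl triflate 20 and the aldehyde 25 agree atom for atom with 27, and no structure needed correction.
- The design change is in the supply of the C3 bromine: it is fixed by the symmetry of 1 because electrophilic bromination of a 2-hydroxy-4-methoxy-6-methylbenzoate is expected to favour C5.
- A telescoped one-pot sequence is counted as one step.

## Route

Step 1
Reactants: 1 3,5-dimethoxytoluene (1,3-dimethoxy-5-methylbenzene)
Product: 3 2-bromo-1,3-dimethoxy-5-methylbenzene, via aryllithium 2 (not isolated)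
Conditions: n-BuLi, TMEDA, THF, 0 °C → rt; BrCH2CH2Br, −78 °C → rt
Reagents that add atoms: 1,2-dibromoethane, BrCCBr
Why: Directed ortho-metalation: the proton between the two methoxy groups is the most acidic ring proton, and aryllithium 2 takes bromine from 1,2-dibromoethane with loss of ethene. The bromine lies on the symmetry axis, so the later C3 position of ring A is fixed here without any regiochemical choice.

Step 2
Reactants: 3 2-bromo-1,3-dimethoxy-5-methylbenzene
Product: 5 3-bromo-2,4-dimethoxy-6-methylbenzaldehyde, via chloro ether 4 (not isolated)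
Conditions: Cl2CHOMe, TiCl4, CH2Cl2, −78 → 0 °C; H2O
Reagents that add atoms: dichloromethyl methyl ether, COC(Cl)Cl; water, O
Why: Rieche formylation (Friedel–Crafts alkylation by the TiCl4-activated dichloromethyl ether, then hydrolysis of 4). The two free positions of 3 are equivalent, each para to one methoxy group and ortho to the other, so only one aldehyde can form.

Step 3
Reactants: 5 3-bromo-2,4-dimethoxy-6-methylbenzaldehyde
Product: 7 3-bromo-2-hydroxy-4-methoxy-6-methylbenzaldehyde, via aryloxydichloroborane 6 (not isolated)
Conditions: BCl3, CH2Cl2, −78 → 0 °C; H2O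
Reagents that add atoms: none
Why: Chelation-controlled ether cleavage: BCl3 binds the aldehyde oxygen and the adjacent C2 methoxy oxygen in a six-membered chelate, and chloride removes that methyl group. The C4 methoxy group, para to the carbonyl, has no such assistance at low temperature.

Step 4
Reactants: 7 3-bromo-2-hydroxy-4-methoxy-6-methylbenzaldehyde
Product: 8 3-bromo-2-hydroxy-4-methoxy-6-methylbenzoic acid
Conditions: NaClO2, NaH2PO4, 2-methyl-2-butene, t-BuOH/THF/H2O, 0 °C → rt
Reagents that add atoms: sodium chlorite (NaClO2), [Na+].[O-]Cl=O
Why: Pinnick oxidation: chlorous acid adds to the aldehyde and fragments to the acid and HOCl. The alkene scavenger consumes the HOCl before it can chlorinate C5.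

Step 5
Reactants: 9 2,5-dimethylresorcinol (2,5-dimethylbenzene-1,3-diol)
Product: 10 2,4-dihydroxy-3,6-dimethylbenzoic acid
Conditions: KHCO3, CO2 (1 atm), glycerol, 130 °C; aq. HCl, 0 °C
Reagents that add atoms: carbon dioxide, O=C=O
Why: Kolbe–Schmitt carboxylation in its hydrogen carbonate variant: the resorcinol monoanion is carboxylated ortho to one hydroxyl and para to the other. C4 and C6 of 9 are equivalent, so only one acid can form.

Step 6
Reactants: 10 2,4-dihydroxy-3,6-dimethylbenzoic acid
Product: 11 benzyl 2,4-dihydroxy-3,6-dimethylbenzoate
Conditions: BnBr, KHCO3, DMF, rt → 40 °C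
Reagents that add atoms: benzyl bromide, BrCc1ccccc1
Why: SN2 alkylation of the carboxylate. KHCO3 ionises only the acid and not the phenols, so the ester should form without ether formation.

Step 7
Reactants: 11 benzyl 2,4-dihydroxy-3,6-dimethylbenzoate
Product: 13 benzyl 4-(allyloxy)-2-(benzyloxy)-3,6-dimethylbenzoate, via allyl ether 12 (not isolated)
Conditions: allyl bromide (1.0 equiv), K2CO3, DMF, rt; then BnBr, 60 °C
Reagents that add atoms: allyl bromide, C=CCBr; benzyl bromide, BrCc1ccccc1
Why: Two-stage Williamson etherification: the free, more acidic C4 hydroxyl is allylated at room temperature by one equivalent of allyl bromide. The hydrogen-bonded C2 hydroxyl reacts only on heating with BnBr.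

Step 8
Reactants: 13 benzyl 4-(allyloxy)-2-(benzyloxy)-3,6-dimethylbenzoate
Product: 14 benzyl 2-(benzyloxy)-4-hydroxy-3,6-dimethylbenzoate
Conditions: Pd(PPh3)4 (cat.), morpholine, THF, rt
Reagents that add atoms: none
Why: Tsuji–Trost deallylation: zerovalent palladium ionises the aryl allyl ether to a π-allyl complex, which morpholine intercepts. The benzyl ether and benzyl ester do not ionise under these conditions.

Step 9
Reactants: 8 3-bromo-2-hydroxy-4-methoxy-6-methylbenzoic acid; 14 benzyl 2-(benzyloxy)-4-hydroxy-3,6-dimethylbenzoate
Product: 16 benzyl 2-(benzyloxy)-4-[(3-bromo-2-hydroxy-4-methoxy-6-methylbenzoyl)oxy]-3,6-dimethylbenzoate, via mixed anhydride 15 (not isolated)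
Conditions: TFAA, toluene, 0 °C → rt; aq. NaHCO3
Reagents that add atoms: none
Why: Esterification through the mixed trifluoroacetic anhydride 15, the classical depside coupling: the free C4' phenol of 14 attacks the activated aroyl carbon. The chelated C2 hydroxyl of 8 is a poor nucleophile, and any O-trifluoroacetate formed is cleaved on hydrogen carbonate work-up.

Step 10
Reactants: 16 benzyl 2-(benzyloxy)-4-[(3-bromo-2-hydroxy-4-methoxy-6-methylbenzoyl)oxy]-3,6-dimethylbenzoate
Product: 20 benzyl 2-(benzyloxy)-4-{[4-methoxy-6-methyl-2-(trifluoromethylsulfonyloxy)-3-(trimethylsilyl)benzoyl]oxy}-3,6-dimethylbenzoate, via trimethylsilyl ether 17 (not isolated), via C3-aryllithium 18 (not isolated), via lithium phenolate 19 (not isolated)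
Conditions: HMDS, THF, 70 °C, then evaporation; n-BuLi, THF, −100 → −78 °C; Tf2O, −100 °C → rt
Reagents that add atoms: hexamethyldisilazane, C[Si](C)(C)N[Si](C)(C)C; trifluoromethanesulfonic anhydride, O=S(=O)(OS(=O)(=O)C(F)(F)F)C(F)(F)F
Why: This is the standard route from an ortho-bromophenol to an ortho-silylaryl triflate. Bromine–lithium exchange at C3 (between two oxygen substituents) should at −100 °C be faster than addition to the two doubly ortho-substituted esters, and aryllithium 18 undergoes the 1,3 oxygen-to-carbon silyl shift (retro-Brook rearrangement) to phenolate 19. Tf2O then sulfonylates the C2 oxygen.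

Step 11
Reactants: 20 benzyl 2-(benzyloxy)-4-{[4-methoxy-6-methyl-2-(trifluoromethylsulfonyloxy)-3-(trimethylsilyl)benzoyl]oxy}-3,6-dimethylbenzoate; 21 N,N-dimethylformamide
Product: 25 benzyl 2-(benzyloxy)-4-[(3-formyl-2-hydroxy-4-methoxy-6-methylbenzoyl)oxy]-3,6-dimethylbenzoate, via C2–C3 aryne 22 (not isolated), via benzoxete 23 (not isolated), via iminium phenolate 24 (not isolated)
Conditions: CsF (3 equiv), DMF, rt; then H2O
Reagents that add atoms: N,N-dimethylformamide (reactant 21 and solvent), CN(C)C=O; water, O
Why: Fluoride attacks the C3 silicon of 20 and triflate leaves from C2 (fluoride-induced 1,2-elimination of an ortho-silylaryl triflate), giving aryne 22. The carbonyl oxygen of 21 adds to C2 and the resulting C3 aryl anion closes onto the iminium carbon, forming a C2–O and a C3–C bond across the former triple bond; the closest known reaction type is aryne insertion into the C=O bond of formamides, which gives salicylaldehydes after hydrolysis. The only ring closed is the transient four-membered benzoxete 23 (formally a [2+2], in fact a stepwise 4-exo-trig attack of the aryl anion on the iminium carbon); it opens by C–O cleavage to the ortho-quinone-methide-type iminium phenolate 24, which water converts to the aldehyde and dimethylamine. No stereocentre remains: the aminal carbon of 23 is racemic and becomes the planar formyl carbon. The step needs regioselectivity, oxygen at C2 and carbon at C3: the σ-withdrawing C4 methoxy group distorts the aryne so that C2 is the more electrophilic terminus and the developing negative charge sits at C3 next to the C–O bond. The C1 ester pulls the other way, but more weakly, and its bulk matters little for the small formamide oxygen. Chemoselectivity rests on the mild, weakly basic conditions: both esters are doubly ortho-substituted, and the benzyl ether leaves no free phenol that could add to the aryne. Slow generation of the aryne in neat 21 should keep its concentration low and favour capture by solvent over reaction with 24.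

Step 12
Reactants: 25 benzyl 2-(benzyloxy)-4-[(3-formyl-2-hydroxy-4-methoxy-6-methylbenzoyl)oxy]-3,6-dimethylbenzoate
Product: 26 3-{[3-(benzyloxy)-4-(benzyloxycarbonyl)-2,5-dimethylphenoxy]carbonyl}-2-hydroxy-6-methoxy-4-methylbenzoic acid
Conditions: NaClO2, NaH2PO4, 2-methyl-2-butene, t-BuOH/THF/H2O, 0 °C → rt
Reagents that add atoms: sodium chlorite (NaClO2), [Na+].[O-]Cl=O
Why: Pinnick oxidation at buffered, weakly acidic pH, under which the depside ester is stable. Excess 2-methyl-2-butene removes HOCl before it can chlorinate C5 or C5'.

Step 13
Reactants: 26 3-{[3-(benzyloxy)-4-(benzyloxycarbonyl)-2,5-dimethylphenoxy]carbonyl}-2-hydroxy-6-methoxy-4-methylbenzoic acid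
Product: 27 squamatic acid, 3-[(4-carboxy-3-hydroxy-2,5-dimethylphenoxy)carbonyl]-2-hydroxy-6-methoxy-4-methylbenzoic acid
Conditions: H2 (1 atm), 10% Pd/C, EtOAc, rt
Reagents that add atoms: none
Why: Hydrogenolysis of the benzyl ester and the benzyl ether under neutral conditions. The aryl ester, the methyl ether and the free acids are not affected.

## Compound list

1 | 3,5-dimethoxytoluene (1,3-dimethoxy-5-methylbenzene) | COc1cc(C)cc(OC)c1 | starting material
2 | (2,6-dimethoxy-4-methylphenyl)lithium | [Li]c1c(OC)cc(C)cc1OC | intermediate (not isolated)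
3 | 2-bromo-1,3-dimethoxy-5-methylbenzene | COc1cc(C)cc(OC)c1Br | intermediate
4 | 2-bromo-4-[chloro(methoxy)methyl]-1,3-dimethoxy-5-methylbenzene (racemic) | COc1cc(C)c(C(Cl)OC)c(OC)c1Br | intermediate (not isolated)
5 | 3-bromo-2,4-dimethoxy-6-methylbenzaldehyde | COc1cc(C)c(C=O)c(OC)c1Br | intermediate
6 | (2-bromo-6-formyl-3-methoxy-5-methylphenoxy)dichloroborane | COc1cc(C)c(C=O)c(OB(Cl)Cl)c1Br | intermediate (not isolated)
7 | 3-bromo-2-hydroxy-4-methoxy-6-methylbenzaldehyde | COc1cc(C)c(C=O)c(O)c1Br | intermediate
8 | 3-bromo-2-hydroxy-4-methoxy-6-methylbenzoic acid | COc1cc(C)c(C(=O)O)c(O)c1Br | intermediate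
9 | 2,5-dimethylresorcinol (2,5-dimethylbenzene-1,3-diol) | Cc1cc(O)c(C)c(O)c1 | starting material
10 | 2,4-dihydroxy-3,6-dimethylbenzoic acid | Cc1cc(O)c(C)c(O)c1C(=O)O | intermediate
11 | benzyl 2,4-dihydroxy-3,6-dimethylbenzoate | Cc1cc(O)c(C)c(O)c1C(=O)OCc1ccccc1 | intermediate
12 | benzyl 4-(allyloxy)-2-hydroxy-3,6-dimethylbenzoate | C=CCOc1cc(C)c(C(=O)OCc2ccccc2)c(O)c1C | intermediate (not isolated)
13 | benzyl 4-(allyloxy)-2-(benzyloxy)-3,6-dimethylbenzoate | C=CCOc1cc(C)c(C(=O)OCc2ccccc2)c(OCc2ccccc2)c1C | intermediate
14 | benzyl 2-(benzyloxy)-4-hydroxy-3,6-dimethylbenzoate | Cc1cc(O)c(C)c(OCc2ccccc2)c1C(=O)OCc1ccccc1 | intermediate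
15 | 3-bromo-2-hydroxy-4-methoxy-6-methylbenzoic trifluoroacetic anhydride | COc1cc(C)c(C(=O)OC(=O)C(F)(F)F)c(O)c1Br | intermediate (not isolated)
16 | benzyl 2-(benzyloxy)-4-[(3-bromo-2-hydroxy-4-methoxy-6-methylbenzoyl)oxy]-3,6-dimethylbenzoate | COc1cc(C)c(C(=O)Oc2cc(C)c(C(=O)OCc3ccccc3)c(OCc3ccccc3)c2C)c(O)c1Br | intermediate
17 | trimethylsilyl ether of 16 (ring A: C2 OSiMe3, C3 Br) | COc1cc(C)c(C(=O)Oc2cc(C)c(C(=O)OCc3ccccc3)c(OCc3ccccc3)c2C)c(O[Si](C)(C)C)c1Br | intermediate (not isolated)
18 | C3-aryllithium from 17 (ring A: C2 OSiMe3, C3 Li) | COc1cc(C)c(C(=O)Oc2cc(C)c(C(=O)OCc3ccccc3)c(OCc3ccccc3)c2C)c(O[Si](C)(C)C)c1[Li] | intermediate (not isolated)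
19 | lithium phenolate after silyl shift (ring A: C2 OLi, C3 SiMe3) | COc1cc(C)c(C(=O)Oc2cc(C)c(C(=O)OCc3ccccc3)c(OCc3ccccc3)c2C)c([O-])c1[Si](C)(C)C.[Li+] | intermediate (not isolated)
20 | benzyl 2-(benzyloxy)-4-{[4-methoxy-6-methyl-2-(trifluoromethylsulfonyloxy)-3-(trimethylsilyl)benzoyl]oxy}-3,6-dimethylbenzoate | COc1cc(C)c(C(=O)Oc2cc(C)c(C(=O)OCc3ccccc3)c(OCc3ccccc3)c2C)c(OS(=O)(=O)C(F)(F)F)c1[Si](C)(C)C | intermediate
21 | N,N-dimethylformamide | CN(C)C=O | starting material
22 | ring A C2–C3 aryne: benzyl 2-(benzyloxy)-4-[(2,3-didehydro-4-methoxy-6-methylbenzoyl)oxy]-3,6-dimethylbenzoate | COC1=CC(C)=C(C(=O)Oc2cc(C)c(C(=O)OCc3ccccc3)c(OCc3ccccc3)c2C)C#C1 | intermediate (not isolated)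
23 | benzoxete: ring A fused at C2–C3 to a four-membered ring, O on C2 and CH(NMe2) on C3 (racemic) | COc1cc(C)c(C(=O)Oc2cc(C)c(C(=O)OCc3ccccc3)c(OCc3ccccc3)c2C)c2OC(N(C)C)c12 | intermediate (not isolated)
24 | iminium phenolate zwitterion (ring A: C2 O−, C3 CH=N+Me2) | COc1cc(C)c(C(=O)Oc2cc(C)c(C(=O)OCc3ccccc3)c(OCc3ccccc3)c2C)c([O-])c1C=[N+](C)C | intermediate (not isolated)
25 | benzyl 2-(benzyloxy)-4-[(3-formyl-2-hydroxy-4-methoxy-6-methylbenzoyl)oxy]-3,6-dimethylbenzoate (benzyl-protected baeomycesic acid) | COc1cc(C)c(C(=O)Oc2cc(C)c(C(=O)OCc3ccccc3)c(OCc3ccccc3)c2C)c(O)c1C=O | intermediate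
26 | 3-{[3-(benzyloxy)-4-(benzyloxycarbonyl)-2,5-dimethylphenoxy]carbonyl}-2-hydroxy-6-methoxy-4-methylbenzoic acid | COc1cc(C)c(C(=O)Oc2cc(C)c(C(=O)OCc3ccccc3)c(OCc3ccccc3)c2C)c(O)c1C(=O)O | intermediate
27 | squamatic acid, 3-[(4-carboxy-3-hydroxy-2,5-dimethylphenoxy)carbonyl]-2-hydroxy-6-methoxy-4-methylbenzoic acid (achiral) | COc1cc(C)c(C(=O)Oc2cc(C)c(C(=O)O)c(O)c2C)c(O)c1C(=O)O | target

## Step count and least certain steps

Total: 13 steps. Longest linear sequence: 9 steps (steps 1–4 then 9–13; the ring B branch, steps 5–8 then 9–13, is equally long).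

**Step 11 (key step).**
- What may go wrong: loss of regiocontrol, with the formamide oxygen adding at C3 because the C1 ester counteracts the C4 methoxy group. The aryne may also be consumed by phenolate 24, by a second aryne or by fluoride. Fluoride-generated phenolate may cleave the depside ester.
- Fallback: this sets out from 16 and bypasses the aryne. A Stille coupling of the C3 bromide with tributyl(vinyl)stannane (Bu3SnCH=CH2, Pd(PPh3)4, toluene, 100 °C; neutral conditions that the free phenol and the esters tolerate) would give the styrene benzyl 2-(benzyloxy)-4-[(3-ethenyl-2-hydroxy-4-methoxy-6-methylbenzoyl)oxy]-3,6-dimethylbenzoate F1. Lemieux–Johnson cleavage of the vinyl group (OsO4 cat., NaIO4, 2,6-lutidine, dioxane/H2O) would then return to the route at 25.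

**Step 10.**
- What may go wrong: addition of n-BuLi or of aryllithium 18 to the depside or benzyl ester, deprotonation of a benzylic methyl group ortho to an ester, or incomplete silyl migration before triflation.
- Fallback: this sets out from 8 and carries out the organolithium chemistry on a fragment with a single, doubly flanked ester and no aryl ester.
  - Benzylation of the carboxylate (BnBr, KHCO3, DMF) would give benzyl 3-bromo-2-hydroxy-4-methoxy-6-methylbenzoate F2.
  - HMDS would give its silyl ether, benzyl 3-bromo-4-methoxy-6-methyl-2-(trimethylsilyloxy)benzoate F3.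
  - n-BuLi at −100 °C would give [3-(benzyloxycarbonyl)-6-methoxy-4-methyl-2-(trimethylsilyloxy)phenyl]lithium F4, which rearranges to lithium 2-(benzyloxycarbonyl)-5-methoxy-3-methyl-6-(trimethylsilyl)phenolate F5.
  - Tf2O would give benzyl 4-methoxy-6-methyl-2-(trifluoromethylsulfonyloxy)-3-(trimethylsilyl)benzoate F6.
  - Neutral hydrogenolysis (H2, Pd/C, EtOAc) would free 4-methoxy-6-methyl-2-(trifluoromethylsulfonyloxy)-3-(trimethylsilyl)benzoic acid F7.
  - Oxalyl chloride with catalytic DMF would give 4-methoxy-6-methyl-2-(trifluoromethylsulfonyloxy)-3-(trimethylsilyl)benzoyl chloride F8.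
  - Acylation of 14 (Et3N, DMAP, CH2Cl2) would return to the route at 20.

**Step 9.**
- What may go wrong: slow acylation, because both partners are hindered; self-condensation of the hydroxy acid through its own phenol; acid-induced loss of the benzyl ether ortho to the ester.
- Fallback: this sets out from 8. Condensation with acetone (TFAA, TFA) would tie the C2 hydroxyl and the carboxyl together as 8-bromo-7-methoxy-2,2,5-trimethyl-4H-1,3-benzodioxin-4-one F9. The sodium phenolate of 14 (NaH, THF) would open it at the carbonyl group with loss of acetone, returning to the route at 16 with the C2 hydroxyl already free.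

**Step 7.**
- What may go wrong: incomplete discrimination between the two phenols in one pot. Residual allyl bromide could alkylate the C2 oxygen, or benzyl bromide could alkylate unreacted C4 oxygen, giving ethers that differ from 13 only in the position of the groups.
- Fallback: this sets out from 11 and separates the two events with a silyl group.
  - TIPSCl and imidazole in DMF would silylate only the free C4 hydroxyl, giving benzyl 2-hydroxy-3,6-dimethyl-4-(triisopropylsilyloxy)benzoate F10.
  - Benzylation of the chelated phenol (BnBr, NaH, THF, 0 °C → rt) would give benzyl 2-(benzyloxy)-3,6-dimethyl-4-(triisopropylsilyloxy)benzoate F11.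
  - Bu4NF in THF would return to the route at 14, bypassing 13.

## Further compounds

F1 | step 11 | benzyl 2-(benzyloxy)-4-[(3-ethenyl-2-hydroxy-4-methoxy-6-methylbenzoyl)oxy]-3,6-dimethylbenzoate | COc1cc(C)c(C(=O)Oc2cc(C)c(C(=O)OCc3ccccc3)c(OCc3ccccc3)c2C)c(O)c1C=C
F2 | step 10 | benzyl 3-bromo-2-hydroxy-4-methoxy-6-methylbenzoate | COc1cc(C)c(C(=O)OCc2ccccc2)c(O)c1Br
F3 | step 10 | benzyl 3-bromo-4-methoxy-6-methyl-2-(trimethylsilyloxy)benzoate | COc1cc(C)c(C(=O)OCc2ccccc2)c(O[Si](C)(C)C)c1Br
F4 | step 10 | [3-(benzyloxycarbonyl)-6-methoxy-4-methyl-2-(trimethylsilyloxy)phenyl]lithium | COc1cc(C)c(C(=O)OCc2ccccc2)c(O[Si](C)(C)C)c1[Li]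
F5 | step 10 | lithium 2-(benzyloxycarbonyl)-5-methoxy-3-methyl-6-(trimethylsilyl)phenolate | COc1cc(C)c(C(=O)OCc2ccccc2)c([O-])c1[Si](C)(C)C.[Li+]
F6 | step 10 | benzyl 4-methoxy-6-methyl-2-(trifluoromethylsulfonyloxy)-3-(trimethylsilyl)benzoate | COc1cc(C)c(C(=O)OCc2ccccc2)c(OS(=O)(=O)C(F)(F)F)c1[Si](C)(C)C
F7 | step 10 | 4-methoxy-6-methyl-2-(trifluoromethylsulfonyloxy)-3-(trimethylsilyl)benzoic acid | COc1cc(C)c(C(=O)O)c(OS(=O)(=O)C(F)(F)F)c1[Si](C)(C)C
F8 | step 10 | 4-methoxy-6-methyl-2-(trifluoromethylsulfonyloxy)-3-(trimethylsilyl)benzoyl chloride | COc1cc(C)c(C(=O)Cl)c(OS(=O)(=O)C(F)(F)F)c1[Si](C)(C)C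
F9 | step 9 | 8-bromo-7-methoxy-2,2,5-trimethyl-4H-1,3-benzodioxin-4-one | COc1cc(C)c2C(=O)OC(C)(C)Oc2c1Br
F10 | step 7 | benzyl 2-hydroxy-3,6-dimethyl-4-(triisopropylsilyloxy)benzoate | Cc1cc(O[Si](C(C)C)(C(C)C)C(C)C)c(C)c(O)c1C(=O)OCc1ccccc1
F11 | step 7 | benzyl 2-(benzyloxy)-3,6-dimethyl-4-(triisopropylsilyloxy)benzoate | Cc1cc(O[Si](C(C)C)(C(C)C)C(C)C)c(C)c(OCc2ccccc2)c1C(=O)OCc1ccccc1
A1 | alternative 1 | benzyl 2-(benzyloxy)-4-{[2-hydroxy-4-methoxy-6-methyl-3-(triisopropylsilyloxymethyl)benzoyl]oxy}-3,6-dimethylbenzoate | COc1cc(C)c(C(=O)Oc2cc(C)c(C(=O)OCc3ccccc3)c(OCc3ccccc3)c2C)c(O)c1CO[Si](C(C)C)(C(C)C)C(C)C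
A2 | alternative 1 | 3-(benzyloxy)-4-(benzyloxycarbonyl)-2,5-dimethylphenyl (E)-5-diazo-3-methyl-4-oxopent-2-enoate | [N-]=[N+]=CC(=O)/C(C)=C/C(=O)Oc1cc(C)c(C(=O)OCc2ccccc2)c(OCc2ccccc2)c1C
A3 | alternative 1 | 1-methoxy-3-(triisopropylsilyloxy)prop-1-yne | COC#CCO[Si](C(C)C)(C(C)C)C(C)C
A4 | alternative 2 | benzyl 4-[(2,4-dihydroxy-6-methylbenzoyl)oxy]-2-hydroxy-3,6-dimethylbenzoate | Cc1cc(O)cc(O)c1C(=O)Oc1cc(C)c(C(=O)OCc2ccccc2)c(O)c1C
A5 | alternative 2 | 6-(2,4-dioxopentyl)-2,2-dimethyl-4H-1,3-dioxin-4-one | CC(=O)CC(=O)CC1=CC(=O)OC(C)(C)O1
A6 | alternative 3 | benzyl 2-(benzyloxy)-4-[(2-hydroxy-4-methoxy-6-methylbenzoyl)oxy]-3,6-dimethylbenzoate | COc1cc(C)c(C(=O)Oc2cc(C)c(C(=O)OCc3ccccc3)c(OCc3ccccc3)c2C)c(O)c1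
A7 | alternative 3 | benzyl 2-(benzyloxy)-4-(but-2-ynoyloxy)-3,6-dimethylbenzoate | CC#CC(=O)Oc1cc(C)c(C(=O)OCc2ccccc2)c(OCc2ccccc2)c1C
A8 | alternative 3 | 1,3-dimethoxy-1-(trimethylsilyloxy)buta-1,3-diene | COC(=C)C=C(OC)O[Si](C)(C)C
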